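Start from teal, the earlier run with 0.50 equiv of second substrate: it stood at 27.4% target after 6.00 h. Amber, with 1 equiv, needed 8.00 h for 27.3%, longer than teal, so read second substrate as a competitor for the catalyst.

in all of them: starting material 0.20 M; free catalyst 15 mol%
- amber: second substrate 1 equiv; reagent 0.95 equiv; capture agent 0.20 M; the very flask that is asked about, followed so far
- teal: second substrate 0.50 equiv; reagent 0.95 equiv; capture agent 0.20 M; run made earlier
- flask: second substrate 1.00 equiv; reagent 0.950 equiv; capture agent 0.200 M; time 8.0 d

| run | time / h | target / % | starting material / % |
|---|---|---|---|
| amber | 8.00 | 27.3 | 60.1 |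
| amber | 25.0 | 34.1 | 49.6 |
| amber | 40.0 | 37.6 | 48.7 |
| amber | 72.0 | 37.0 | 49.7 |
| amber | 96.0 | 37.6 | 48.7 |
| amber | 120 | 37.6 | 47.1 |
| amber | 144 | 36.7 | 49.8 |
| teal | 0.833 | 8.4 | 81.8 |
| teal | 2.50 | 16.2 | 72.9 |
| teal | 5.00 | 26.2 | 61.8 |
| teal | 6.00 | 27.4 | 60.2 |
| teal | 10.0 | 34.2 | 53.6 |
| teal | 12.0 | 36.4 | 51.0 |
| teal | 15.0 | 37.6 | 49.5 |

(each reading ± 1 percentage point)

- autumn: change nothing and wait 15 d more
- noon: at 8.0 d take out 90% of the target then present, then wait 15 d
- dusk: at 8.0 d add reagent, 100% of the amount charged, then wait 15 d
- winter: at 8.0 d add free catalyst, 100% of the amount charged, then wait 15 d

- removed target is counted in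
- additions bring no volume worth counting

- target, in percent of the starting material first charged, at 8.0 d
- which option adds most target ("none" when 2 percentage points or less is all one gets) (autumn / noon / dusk / winter / none)
- target present, with what was taken out counted in, in percent of the starting material first charged, after noon
- target present, with what was taken out counted in, in percent of the starting material first charged, after winter

Reckon amber first. Take the mean of its readings from 40.0 h on, which stay flat within the scatter:

plateau = 37.3%

Next ask what stopped it. At 96.0 h, target and starting material leave 13.7% unaccounted for, close to the loading of 15 mol%, so read that as catalyst locked away, each catalyst roughly once. Each catalyst then made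

turnovers = plateau / loading = 2.49

Expect nothing, then, from waiting, from taking out target or from adding reagent, and put noon at the plateau. A new dose of catalyst is the option to examine, and at the same turnovers it gives 74.6%.

That doubling is the weak link, since it charges one reagent per target. Second substrate is a substrate too, so make my own assumption that each equivalent of it draws reagent on equal footing with starting material:

cost = 1 + c(second substrate) / c(starting material) = 2.00 reagent per target

Now define the reagent budget, the target that the charged reagent pays for, counting reagent as the limiting reagent:

budget = c(reagent) / (cost × c(starting material)) = 47.5%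

So winter can add about 10 percentage points, which is more than the margin of 2 points but less than the plateau. Commit to winter, ending near the budget.

The forecast gives 37.3% now, 37.8% after noon and winter as the best option, the option my reckoning names too. For winter it says “Fresh catalyst should give about 30 more” and sets 68%, higher than my budget.

The flask gives 36.6% at the asked time. Autumn adds 0 points, noon 0 points and dusk 0 points, with noon standing at 36.6%. Winter adds 10 points and reaches 47.0%, so the best option is winter.

    catalyst intermediate A + capture agent → trapped intermediate (k = 1.70 M⁻¹ h⁻¹)
    reagent + catalyst intermediate A → free catalyst + target (k = 6.90 M⁻¹ h⁻¹)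
    starting material + free catalyst ⇌ catalyst intermediate A (K = 9.70 M⁻¹, k = 240 M⁻¹ h⁻¹)
    reagent + catalyst intermediate B → free catalyst + second product (k = 9.10 M⁻¹ h⁻¹)
    second substrate + free catalyst ⇌ catalyst intermediate B (K = 5.10 M⁻¹, k = 270 M⁻¹ h⁻¹)

In amber the reagent step gives catalyst intermediate A a half-life of 0.77 h at 2.76 h, against 2.0 h for capture with the other concentrations as charged, and by 192 h the trapped intermediate holds 100% of the catalyst. Second product then stands at 0.0613 M beside 36.6% target, which is 1.84 reagent per target, less than the reckoned cost, and this cost puts the budget at 51.7%, above the 47.0% of winter.

Take the neighbour with 0.80 M starting material and the same equivalents. The budget reads equivalents, so there it is again 47.5% at the reckoned cost and 51.7% at the cost read in amber. Computed, it gives 51.1% target, with reagent down to 0.0595% of its charge and the first to run out.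

The data are simulated with made-up constants; the scatter is artificial.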